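**Plan**

- Numbering: the bicyclic core is numbered as a chromane (O1, C2, C3, C4, C4a, C5, C6, C7, C8, C8a). The retrosynthesis cuts C8–C8a (carbocycle), then O1–C8a and C4a–C8a (C8a = CS2), then C7–C8 (Claisen with a glutarate half-ester), then C6–prenyl, and finally a temporary 2-pyranone ring back to methyl acetoacetate, a hydroxy amide (C2–C4) and a cyclobutylmethyl iodide.
- Enabling feature: C8a is a vinylogous carbonate carbon, bonded to O1 and conjugated through C4a with the C4 and C5 carbonyls, so it stands at the CO2 oxidation level. It can enter as CS2 on C4a and then take O1 and C8 by two addition–eliminations; because O1–C8a is made first, the dihydropyranone can only be fused at C4a–C8a.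
- Forward order: acetoacetate alkylation → 4-hydroxy-2-pyranone (its lactone carbonyl is the later C7, its C3 the later C6) → prenylation at C6 → lactone opening by the glutarate enolate → decarboxylation → CS2/MeI → dihydropyranone ring → carbocycle → saponification.
- Stereochemistry: cyclobutane from (−)-verbenone; C2/C3 from methyl (R)-3-hydroxybutanoate (Fráter–Seebach; the trans arrangement is also the thermodynamic one); benzylic carbon from desymmetrised 3-phenylglutaric anhydride; C6 by ligand-controlled allylic alkylation.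

Key step: step 16

Assumption: in the catalyst-controlled step 8 the catalyst antipode written is the working choice; if the first analytical run shows the opposite sense, the mirror-image (pseudoenantiomeric) catalyst is taken and nothing else changes. In step 11 the ligand antipode that leads to (3R)-17 is assigned by the first analytical run.

**Route**

Step 1
Reactants: 1 (1S,5S)-(−)-verbenone
Product: 3 cis-pinononic acid [(1S,3R)-3-acetyl-2,2-dimethylcyclobutane-1-carboxylic acid], via α-keto acid 2 (not isolated)
Conditions: RuCl3·xH2O (2 mol%), NaIO4 (4.1 equiv), CCl4/MeCN/H2O, rt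
Reagents that add atoms: sodium periodate, [Na+].[O-]I(=O)(=O)=O; water, O
Why: Catalytic RuO4 cleaves the enone C=C (oxidative alkene cleavage), the α-keto acid 2 loses its carboxyl carbon as CO2 under the same oxidant, and both ring stereocentres are untouched, so the cis acid should result.

Step 2
Reactants: 3 cis-pinononic acid
Product: 4 (1S,3S)-2,2-dimethyl-3-(prop-1-en-2-yl)cyclobutane-1-carboxylic acid
Conditions: Ph3PCH3Br (2.5 equiv), KOtBu (2.4 equiv), THF, 0 °C → rt
Reagents that add atoms: methyltriphenylphosphonium bromide, C[P+](c1ccccc1)(c1ccccc1)c1ccccc1.[Br-]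
Why: Wittig methylenation of the methyl ketone on the carboxylate salt; the excess ylide should olefinate faster than it enolises the ketone, so the cis ring configuration should be kept.

Step 3
Reactants: 4 isopropenyl acid
Product: 5 [(1S,3S)-2,2-dimethyl-3-(prop-1-en-2-yl)cyclobutyl]methanol
Conditions: LiAlH4, Et2O, 0 °C → rt
Reagents that add atoms: none
Why: Hydride reduction of the carboxylic acid to the primary alcohol; the 1,1-disubstituted alkene is inert to LiAlH4.

Step 4
Reactants: 5 cyclobutylmethanol
Product: 6 (1S,3S)-1-(iodomethyl)-2,2-dimethyl-3-(prop-1-en-2-yl)cyclobutane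
Conditions: I2, PPh3, imidazole, CH2Cl2, 0 °C → rt
Reagents that add atoms: iodine, II
Why: Appel-type iodination by SN2 at the primary carbon, without a cationic intermediate that could open or rearrange the cyclobutane.

Step 5
Reactants: 7 methyl (R)-3-hydroxybutanoate
Product: 8 methyl (2R,3R)-3-hydroxy-2-methylbutanoate
Conditions: LiN(iPr)2 (2.2 equiv), THF, −78 → −20 °C; MeI, DMPU, −78 → 0 °C
Reagents that add atoms: iodomethane, CI
Why: Fráter–Seebach alkylation: the chelated lithium alkoxide–enolate is methylated on the face away from the C-3 methyl, which sets the anti (2R,3R) relationship.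

Step 6
Reactants: 8 anti hydroxy ester
Product: 9 (2R,3R)-3-hydroxy-N-methoxy-N,2-dimethylbutanamide
Conditions: MeNH(OMe)·HCl (2.5 equiv), iPrMgCl (5 equiv), THF, −20 → 0 °C
Reagents that add atoms: N,O-dimethylhydroxylamine hydrochloride, CNOC.Cl
Why: Weinreb amide formation from the ester with the chloromagnesium amide; the magnesium alkoxide of the free hydroxyl suppresses α-epimerisation and β-elimination.

Step 7
Reactants: 9 hydroxy Weinreb amide
Product: 10 (2R,3R)-3-[(tert-butyldimethylsilyl)oxy]-N-methoxy-N,2-dimethylbutanamide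
Conditions: TBSCl, imidazole, DMF, rt
Reagents that add atoms: tert-butyldimethylsilyl chloride, CC(C)(C)[Si](C)(C)Cl
Why: Silylation of the secondary alcohol, needed to carry this oxygen through the enolate, palladium and CS2 steps.

Step 8
Reactants: 11 3-phenylglutaric anhydride
Product: 12 (3R)-5-(allyloxy)-5-oxo-3-phenylpentanoic acid
Conditions: allyl alcohol (5 equiv), quinine-derived 3,5-bis(trifluoromethyl)benzenesulfonamide catalyst (10 mol%), MTBE, −20 °C
Reagents that add atoms: allyl alcohol, C=CCO
Why: Enantioselective alcoholysis (desymmetrisation) of the prochiral anhydride by a bifunctional cinchona sulfonamide, which binds the anhydride by hydrogen bonding and delivers the alcohol by general-base catalysis to one enantiotopic carbonyl, setting the benzylic centre.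

Step 9
Reactants: 13 methyl acetoacetate; 6 cyclobutylmethyl iodide
Product: 14 methyl 2-{[(1R,3S)-2,2-dimethyl-3-(prop-1-en-2-yl)cyclobutyl]methyl}-3-oxobutanoate (C-2 epimers)
Conditions: 13 (2.5 equiv), NaH (2.4 equiv), DMF, 0 °C; then 6, 60 °C
Reagents that add atoms: none
Why: Acetoacetic ester alkylation (SN2 C-alkylation of the stabilised enolate); excess enolate limits dialkylation and the new α-centre is later made quaternary, so its configuration does not matter.

Step 10
Reactants: 14 alkylated acetoacetate; 10 silyloxy Weinreb amide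
Product: 16 3-(cyclobutylmethyl)-6-[(2R,3R)-3-silyloxybutan-2-yl]-4-hydroxy-2-pyranone, via triketo ester 15 (not isolated)
Conditions: NaH (1.1 equiv), THF, 0 °C; n-BuLi (1.05 equiv), 0 °C; 10, −78 → 0 °C; aq. HCl; then DBU, toluene, 80 °C
Reagents that add atoms: none
Why: γ-Acylation of the acetoacetate dianion by the Weinreb amide (stable tetrahedral adduct, no over-addition), then base-mediated enol lactonisation of the 3,5-dioxo ester to the 4-hydroxy-2-pyranone; the side-chain stereocentres should survive because the dicarbonyl is held as its anion in both stages.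

Step 11
Reactants: 16 4-hydroxy-2-pyranone
Product: 17 (3R)-3-(cyclobutylmethyl)-3-prenyl-6-[(2R,3R)-3-silyloxybutan-2-yl]pyran-2,4-dione
Conditions: prenyl acetate (1.5 equiv), Pd2(dba)3·CHCl3 (2.5 mol%), DACH-phenyl Trost ligand (7.5 mol%) of the handedness that gives (3R)-17, Et3N (1.1 equiv), CH2Cl2, 0 °C
Reagents that add atoms: prenyl acetate, CC(C)=CCOC(C)=O
Why: Proposed new method: zerovalent palladium ionises prenyl acetate to a cationic π-prenyl complex, the acidic pyranone (as its ammonium salt) attacks the unsubstituted allyl terminus through C-3 from outside the metal, O-prenyl ethers re-ionise and so drain to the C-3 product, and the chiral pocket of the diphosphine has to tell the lactone flank from the enone flank of the flat nucleophile to set C-3 (R); the closest known reactions are the non-asymmetric palladium-catalysed C-3 allylation of 4-hydroxy-2-pyranones to 3,3-disubstituted pyran-2,4-diones and the Tsuji–Trost asymmetric allylic alkylation (including prenylation) of prochiral cyclic β-dicarbonyl and oxindole nucleophiles with this ligand class.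

Step 12
Reactants: 17 (3R)-pyran-2,4-dione; 12 (R)-monoallyl hemiester
Product: 18 ring-opened allyl β-keto ester acid (epimers at the new ester-bearing carbon)
Conditions: 12 (2.2 equiv), LiN(iPr)2 (4.5 equiv), THF, −78 °C; then 17, −78 → −40 °C; aq. HCl to pH 3
Reagents that add atoms: none
Why: Crossed Claisen acylation: the carboxylate protects its own α-carbon, so only the allyl ester enolises, and this enolate opens the vinylogous anhydride at the lactone carbonyl (enol-lactone opening of the Fujimoto–Belleau type), releasing the 1,3-diketone as its enolate; the new β-keto ester centre is a mixture that is removed in step 13.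

Step 13
Reactants: 18 allyl β-keto ester acid
Product: 20 triketo acid with a free C-8 methylene, via β-keto acid 19 (not isolated)
Conditions: Pd(OAc)2 (5 mol%), PPh3 (20 mol%), HCO2H, Et3N, THF, rt → 40 °C
Reagents that add atoms: none
Why: Tsuji deallylation with formate as hydride donor gives the β-keto acid 19, which decarboxylates on gentle warming; formate intercepts the π-allyl complex so that neither the diketone nor the new enol is C-allylated.

Step 14
Reactants: 20 triketo acid
Product: 21 bis(methylthio)methylidene triketone methyl ester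
Conditions: K2CO3 (4 equiv), CS2 (2 equiv), DMF, 0 °C → rt; then MeI (4 equiv)
Reagents that add atoms: carbon disulfide, S=C=S; iodomethane, CI
Why: Ketene dithioacetal formation: carbonate deprotonates only the 1,3-diketone carbon (the later C-4a), not the methylene of the simple ketone; the enolate adds to CS2 and double S-methylation follows, while the carboxylate is methylated to the ester in the same flask.

Step 15
Reactants: 21 ketene dithioacetal
Product: 23 5-acyl-6-(methylthio)-2,3-dimethyl-2,3-dihydropyran-4-one, via hydroxy dithioacetal 22 (not isolated)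
Conditions: HF·pyridine, pyridine, THF, 0 °C → rt
Reagents that add atoms: none
Why: Fluoride desilylation frees the C-2 hydroxyl, which closes the dihydropyranone by 6-endo-trig addition–elimination at C-8a, the only carbon carrying a leaving group (a hemiketal at the C-5 carbonyl cannot dehydrate), with loss of methanethiol and retention of both stereocentres.

Step 16
Reactants: 23 methylthio dihydropyranone
Product: 24 methyl ester of the target
Conditions: LiN(SiMe3)2 (1.5 equiv), THF, −78 → 0 °C; then aq. HCl
Reagents that add atoms: none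
Why: LiN(SiMe3)2 removes a proton from the C-8 methylene, the only enolisable position of the C-7 ketone because C-6 is quaternary, and the enolate carbon adds to C-8a of the 6-(methylthio)dihydropyranone, a push–pull alkene activated by both the C-4 and C-5 carbonyls; collapse of the stabilised adduct expels methanethiolate (nucleophilic vinylic substitution by addition–elimination), and the thiolate then deprotonates C-8 so that the product rests as the vinylogous-acid anion, which should make the sequence irreversible. The closest known reaction type is the displacement of methylthio groups from α-oxo ketene dithioacetals and 2-(methylthio)pyran-4-ones by ketone enolates, here in intramolecular form. The carbocycle closes in a 6-endo-trig mode at the electrophile (the C-4a=C-8a bond lies inside the new ring) with the enolate double bond also endocyclic. No new stereocentre arises, since C-8 ends sp2, and C-6, the benzylic carbon and the four remote centres are not touched. The step needs C- rather than O-attack of the enolate, secured by the soft Michael-type acceptor and the stability of the conjugated trione anion, and deprotonation at C-8 rather than at C-3, secured by the higher acidity and accessibility of the C-8 methylene at −78 °C, which also keeps the pyranone from opening by retro-oxa-Michael reaction. Which carbon is attacked is not in question, because C-8a alone bears a leaving group and already carries O-1, so the fusion of the dihydropyranone is fixed before the carbocycle exists.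

Step 17
Reactants: 24 methyl ester
Product: 25 CNP0103716.3 (target acid)
Conditions: LiOH·H2O (5 equiv), THF/H2O, rt; then 1 M HCl to pH 3
Reagents that add atoms: lithium hydroxide, [Li+].[OH-]
Why: Saponification of the methyl ester; the core is present as its delocalised vinylogous-acid anion, which should shield the 1,3-dicarbonyl array from retro-Claisen cleavage and C-3 from enolisation, and acidification gives the acid.

**Compound list**

1 | (1S,5S)-(−)-verbenone | CC1=CC(=O)[C@H]2C[C@@H]1C2(C)C | starting material
2 | 2-[(1S,3R)-3-acetyl-2,2-dimethylcyclobutyl]-2-oxoacetic acid | CC(=O)[C@@H]1C[C@H](C(=O)C(=O)O)C1(C)C | intermediate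
3 | (1S,3R)-3-acetyl-2,2-dimethylcyclobutane-1-carboxylic acid (cis-pinononic acid) | CC(=O)[C@@H]1C[C@H](C(=O)O)C1(C)C | intermediate
4 | (1S,3S)-2,2-dimethyl-3-(prop-1-en-2-yl)cyclobutane-1-carboxylic acid | C=C(C)[C@@H]1C[C@H](C(=O)O)C1(C)C | intermediate
5 | [(1S,3S)-2,2-dimethyl-3-(prop-1-en-2-yl)cyclobutyl]methanol | C=C(C)[C@@H]1C[C@H](CO)C1(C)C | intermediate
6 | (1S,3S)-1-(iodomethyl)-2,2-dimethyl-3-(prop-1-en-2-yl)cyclobutane | C=C(C)[C@@H]1C[C@H](CI)C1(C)C | intermediate
7 | methyl (R)-3-hydroxybutanoate | COC(=O)C[C@@H](C)O | starting material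
8 | methyl (2R,3R)-3-hydroxy-2-methylbutanoate | COC(=O)[C@H](C)[C@@H](C)O | intermediate
9 | (2R,3R)-3-hydroxy-N-methoxy-N,2-dimethylbutanamide | CON(C)C(=O)[C@H](C)[C@@H](C)O | intermediate
10 | (2R,3R)-3-[(tert-butyldimethylsilyl)oxy]-N-methoxy-N,2-dimethylbutanamide | CON(C)C(=O)[C@H](C)[C@@H](C)O[Si](C)(C)C(C)(C)C | intermediate
11 | 3-phenylglutaric anhydride (4-phenyloxane-2,6-dione) | O=C1CC(c2ccccc2)CC(=O)O1 | starting material
12 | (3R)-5-(allyloxy)-5-oxo-3-phenylpentanoic acid | C=CCOC(=O)C[C@@H](CC(=O)O)c1ccccc1 | intermediate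
13 | methyl acetoacetate | CC(=O)CC(=O)OC | starting material
14 | methyl 2-{[(1R,3S)-2,2-dimethyl-3-(prop-1-en-2-yl)cyclobutyl]methyl}-3-oxobutanoate (C-2 epimers) | C=C(C)[C@@H]1C[C@H](CC(C(C)=O)C(=O)OC)C1(C)C | intermediate
15 | methyl (6R,7R)-7-[(tert-butyldimethylsilyl)oxy]-2-{[(1R,3S)-2,2-dimethyl-3-(prop-1-en-2-yl)cyclobutyl]methyl}-6-methyl-3,5-dioxooctanoate (C-2 epimers) | C=C(C)[C@@H]1C[C@H](CC(C(=O)OC)C(=O)CC(=O)[C@H](C)[C@@H](C)O[Si](C)(C)C(C)(C)C)C1(C)C | intermediate
16 | 6-{(2R,3R)-3-[(tert-butyldimethylsilyl)oxy]butan-2-yl}-3-{[(1R,3S)-2,2-dimethyl-3-(prop-1-en-2-yl)cyclobutyl]methyl}-4-hydroxy-2H-pyran-2-one | C=C(C)[C@@H]1C[C@H](CC2=C(O)C=C([C@H](C)[C@@H](C)O[Si](C)(C)C(C)(C)C)OC2=O)C1(C)C | intermediate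
17 | (3R)-6-{(2R,3R)-3-[(tert-butyldimethylsilyl)oxy]butan-2-yl}-3-{[(1R,3S)-2,2-dimethyl-3-(prop-1-en-2-yl)cyclobutyl]methyl}-3-(3-methylbut-2-en-1-yl)-2H-pyran-2,4(3H)-dione | C=C(C)[C@@H]1C[C@H](C[C@@]2(CC=C(C)C)C(=O)OC([C@H](C)[C@@H](C)O[Si](C)(C)C(C)(C)C)=CC2=O)C1(C)C | intermediate
18 | (3R,6R,10R,11R)-4-[(allyloxy)carbonyl]-11-[(tert-butyldimethylsilyl)oxy]-6-{[(1R,3S)-2,2-dimethyl-3-(prop-1-en-2-yl)cyclobutyl]methyl}-10-methyl-6-(3-methylbut-2-en-1-yl)-5,7,9-trioxo-3-phenyldodecanoic acid (C-4 epimers) | C=C(C)[C@@H]1C[C@H](C[C@@](CC=C(C)C)(C(=O)C(C(=O)OCC=C)[C@@H](CC(=O)O)c2ccccc2)C(=O)CC(=O)[C@H](C)[C@@H](C)O[Si](C)(C)C(C)(C)C)C1(C)C | intermediate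
19 | 4-carboxy analogue of 18 (the β-keto acid formed by loss of the allyl group; C-4 epimers) | C=C(C)[C@@H]1C[C@H](C[C@@](CC=C(C)C)(C(=O)C(C(=O)O)[C@@H](CC(=O)O)c2ccccc2)C(=O)CC(=O)[C@H](C)[C@@H](C)O[Si](C)(C)C(C)(C)C)C1(C)C | intermediate
20 | (3S,6S,10R,11R)-11-[(tert-butyldimethylsilyl)oxy]-6-{[(1R,3S)-2,2-dimethyl-3-(prop-1-en-2-yl)cyclobutyl]methyl}-10-methyl-6-(3-methylbut-2-en-1-yl)-5,7,9-trioxo-3-phenyldodecanoic acid (same spatial arrangement at C-3 and C-6 as in 18; the CIP labels change with the substituents) | C=C(C)[C@@H]1C[C@H](C[C@@](CC=C(C)C)(C(=O)C[C@@H](CC(=O)O)c2ccccc2)C(=O)CC(=O)[C@H](C)[C@@H](C)O[Si](C)(C)C(C)(C)C)C1(C)C | intermediate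
21 | methyl (3S,6S,10R,11R)-8-[bis(methylsulfanyl)methylidene]-11-[(tert-butyldimethylsilyl)oxy]-6-{[(1R,3S)-2,2-dimethyl-3-(prop-1-en-2-yl)cyclobutyl]methyl}-10-methyl-6-(3-methylbut-2-en-1-yl)-5,7,9-trioxo-3-phenyldodecanoate | C=C(C)[C@@H]1C[C@H](C[C@@](CC=C(C)C)(C(=O)C[C@@H](CC(=O)OC)c2ccccc2)C(=O)C(=C(SC)SC)C(=O)[C@H](C)[C@@H](C)O[Si](C)(C)C(C)(C)C)C1(C)C | intermediate
22 | 11-hydroxy analogue of 21 (silyl group removed) | C=C(C)[C@@H]1C[C@H](C[C@@](CC=C(C)C)(C(=O)C[C@@H](CC(=O)OC)c2ccccc2)C(=O)C(=C(SC)SC)C(=O)[C@H](C)[C@@H](C)O)C1(C)C | intermediate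
23 | methyl (3S,6S)-6-{[(1R,3S)-2,2-dimethyl-3-(prop-1-en-2-yl)cyclobutyl]methyl}-6-{[(2R,3R)-2,3-dimethyl-6-(methylsulfanyl)-4-oxo-3,4-dihydro-2H-pyran-5-yl]carbonyl}-9-methyl-5-oxo-3-phenyldec-8-enoate | C=C(C)[C@@H]1C[C@H](C[C@@](CC=C(C)C)(C(=O)C[C@@H](CC(=O)OC)c2ccccc2)C(=O)C2=C(SC)O[C@H](C)[C@@H](C)C2=O)C1(C)C | intermediate
24 | methyl (3S)-3-[(2R,3R,6R)-6-{[(1R,3S)-2,2-dimethyl-3-(prop-1-en-2-yl)cyclobutyl]methyl}-5-hydroxy-2,3-dimethyl-6-(3-methylbut-2-en-1-yl)-4,7-dioxo-3,4,6,7-tetrahydro-2H-chromen-8-yl]-3-phenylpropanoate | C=C(C)[C@@H]1C[C@H](C[C@@]2(CC=C(C)C)C(=O)C([C@@H](CC(=O)OC)c3ccccc3)=C3O[C@H](C)[C@@H](C)C(=O)C3=C2O)C1(C)C | intermediate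
25 | CNP0103716.3: (3S)-3-[(2R,3R,6R)-6-{[(1R,3S)-2,2-dimethyl-3-(prop-1-en-2-yl)cyclobutyl]methyl}-5-hydroxy-2,3-dimethyl-6-(3-methylbut-2-en-1-yl)-4,7-dioxo-3,4,6,7-tetrahydro-2H-chromen-8-yl]-3-phenylpropanoic acid | C=C(C)[C@@H]1C[C@H](C[C@@]2(CC=C(C)C)C(=O)C([C@@H](CC(=O)O)c3ccccc3)=C3O[C@H](C)[C@@H](C)C(=O)C3=C2O)C1(C)C | target

**Step count and risks**

Total step count: 17. Longest linear sequence: 13 steps (steps 1–4, then 9–17).

Steps most likely to fail:

1. Step 11 (proposed new method). What may go wrong: poor facial selectivity at C-3 of the flat pyranone anion, or erosion of an initial selectivity through reversible ionisation of the C-3–prenyl bond; O-prenylation or attack at the substituted allyl terminus are lesser concerns. Fallback with known chemistry, setting out from 16 and coming back at 17: the ligand-controlled step is replaced by the known non-asymmetric C-3 allylation of 4-hydroxy-2-pyranones (Pd(PPh3)4, prenyl acetate, Et3N, THF). This should give 17 together with its C-3 epimer, the (3S)-pyran-2,4-dione F1. The two are diastereomers (four other stereocentres are present) and are to be separated by preparative chromatography. F1 is then re-exposed to Pd(PPh3)4 in THF, where reversible ionisation of its C-3–prenyl bond (the leaving group is the strongly stabilised pyranone anion) should re-equilibrate it to the 17/F1 mixture for a further separation cycle.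

2. Step 12. What may go wrong: the strongly basic lithium dianion may act as a base at the side-chain CH next to C-6 of the pyrandione or add at the wrong carbonyl, and the quaternary C-3 may slow acylation at the lactone carbonyl until proton transfer wins. Fallback, setting out from 11 and 17 and coming back at 20: the same cinchona-catalysed desymmetrisation of 11 is run with phenylmethanethiol in place of allyl alcohol, giving the hemithioester (3R)-5-(benzylsulfanyl)-5-oxo-3-phenylpentanoic acid F2. The thioester is enolised under soft conditions (MgBr2·OEt2, iPr2NEt, CH2Cl2, no strong base) and C-acylated by 17, giving the β-keto thioester F3. AgO2CCF3 in wet THF then hydrolyses the thioester to the β-keto acid 19, which loses CO2 on gentle warming and joins the route at 20.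

3. Step 16 (key step). What may go wrong: O- instead of C-attack of the enolate, or competing deprotonation at C-3 of the dihydropyranone followed by retro-oxa-Michael ring opening, which would scramble C-2 and C-3. Fallback, setting out from 21 and coming back at 24: the two substitutions at C-8a are run in the opposite order. LiN(SiMe3)2 (THF, −78 → 0 °C) on 21 closes the C-8–C-8a bond first, on the more electrophilic bis(methylthio)alkene and while no base-labile pyranone exists, giving the methylthio-substituted cyclohexadienone F4. HF·pyridine then removes the silyl group, and the freed hydroxyl displaces the remaining methylthio group at C-8a to give 24. The price of this order is that the oxygen must choose C-8a over the C-5 carbonyl in the last closure, which is why it is the fallback and not the main route.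

Further compounds
F1 | step 11 | (3S)-6-{(2R,3R)-3-[(tert-butyldimethylsilyl)oxy]butan-2-yl}-3-{[(1R,3S)-2,2-dimethyl-3-(prop-1-en-2-yl)cyclobutyl]methyl}-3-(3-methylbut-2-en-1-yl)-2H-pyran-2,4(3H)-dione | C=C(C)[C@@H]1C[C@H](C[C@]2(CC=C(C)C)C(=O)OC([C@H](C)[C@@H](C)O[Si](C)(C)C(C)(C)C)=CC2=O)C1(C)C
F2 | step 12 | (3R)-5-(benzylsulfanyl)-5-oxo-3-phenylpentanoic acid | O=C(SCc1ccccc1)C[C@@H](CC(=O)O)c1ccccc1
F3 | step 12 | S-benzyl thioester analogue of 18: (3R,6R,10R,11R)-4-[(benzylsulfanyl)carbonyl]-11-[(tert-butyldimethylsilyl)oxy]-6-{[(1R,3S)-2,2-dimethyl-3-(prop-1-en-2-yl)cyclobutyl]methyl}-10-methyl-6-(3-methylbut-2-en-1-yl)-5,7,9-trioxo-3-phenyldodecanoic acid (C-4 epimers) | C=C(C)[C@@H]1C[C@H](C[C@@](CC=C(C)C)(C(=O)C(C(=O)SCc2ccccc2)[C@@H](CC(=O)O)c2ccccc2)C(=O)CC(=O)[C@H](C)[C@@H](C)O[Si](C)(C)C(C)(C)C)C1(C)C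
F4 | step 16 | methyl (3S)-3-[(5R)-3-{(2R,3R)-3-[(tert-butyldimethylsilyl)oxy]-2-methylbutanoyl}-5-{[(1R,3S)-2,2-dimethyl-3-(prop-1-en-2-yl)cyclobutyl]methyl}-4-hydroxy-5-(3-methylbut-2-en-1-yl)-2-(methylsulfanyl)-6-oxocyclohexa-1,3-dien-1-yl]-3-phenylpropanoate | C=C(C)[C@@H]1C[C@H](C[C@@]2(CC=C(C)C)C(=O)C([C@@H](CC(=O)OC)c3ccccc3)=C(SC)C(C(=O)[C@H](C)[C@@H](C)O[Si](C)(C)C(C)(C)C)=C2O)C1(C)C
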